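**Plan**

- Retrosynthesis: the C13 acetate and two 4-methoxybenzyl (PMB) ethers go first. The C1 ketone / C5=C6 enol-lactone pair is then traced to a Grob fragmentation, which means re-making a C1–C6 bond that the target lacks (cis-fused tricycle: ring A = C1–C6, ring B = C1, C6–C10, butenolide on C6–C7). Ring A is cut at C2–C3 (ring-closing metathesis, then H2), C5–C6 by a Mukaiyama aldol, C1–C6 by a Dieckmann closure, and the butenolide by an intramolecular Horner–Wadsworth–Emmons reaction.
- Forward: lactone 1 → butenolide 11 → ring B (13) → C6 side chain (17) → C1 vinyl carbinol (20) → ring A by C2–C3 closure (21) → fragmentation of C1–C6 to the ten-membered ring (27) → deprotection and acetylation (29).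
- Enabling feature: C1 (ketone carbon) and C6 (the oxygen-bearing alkylidene carbon of the enol lactone, C5=C6) face each other across the ten-membered ring. A C1 alkoxide and a C5 sulfonate across a C1–C6 bond fragment to exactly C1=O plus C5=C6–O. The bond can therefore be borrowed, so that C2–C3 closes a cyclohexene (ring A) on a cyclohexane (ring B).
- Stereochemistry: C8 from (R)-lactone 1, C10 by trans-methylation, C4 by asymmetric palladium-catalysed allylic etherification. C1, C5 and C6 (all erased by the fragmentation) are set by substrate control, and the (Z)-C5=C6 geometry by the anti-periplanar fragmentation.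

Key step: step 15

Remark (assumption): germacrane locants of the target are used for all intermediates (C1 ketone carbon, C4 carbinol carbon, C5=C6 exocyclic alkene, C7=C11, C12 lactone C=O, C13 CH2O, C8 ester carbon, C10 methyl-bearing carbon); "β" is the face of ring B that carries the C10 methyl group; 1, 6, 7 and 14 are taken as commercial.

Step 1
Reactants: 1 (R)-5-[(trityloxy)methyl]dihydrofuran-2(3H)-one
Product: 2 (3S,5R)-3-methyl-5-[(trityloxy)methyl]dihydrofuran-2(3H)-one
Conditions: LDA, THF, −78 °C; MeI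
Reagents that add atoms: iodomethane, CI
Why: Lithium enolate alkylation of a γ-substituted butyrolactone; MeI should enter anti to the C5 substituent and give the trans-3,5 product, which sets C10 (S) relative to C8 (R).

Step 2
Reactants: 2 trans-methyl trityl lactone
Product: 3 (2R,4S)-4-methyl-5-oxotetrahydrofuran-2-carboxylic acid
Conditions: CrO3, H2SO4, H2O, acetone, 0 °C to rt
Reagents that add atoms: water, O
Why: Jones oxidation; the acidic medium should cleave the trityl ether and the freed primary alcohol is oxidised through its aldehyde hydrate to the acid, the lactone and both stereocentres staying untouched.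

Step 3
Reactants: 3 lactone acid
Product: 5 (3S,5R)-5-(diazoacetyl)-3-methyldihydrofuran-2(3H)-one, via acid chloride 4 (not isolated)
Conditions: (COCl)2, DMF (cat.), CH2Cl2, 0 °C; then CH2N2, Et2O, 0 °C
Reagents that add atoms: diazomethane, C=[N+]=[N-]
Why: Acid chloride formation and C-acylation of diazomethane (first stage of the Arndt–Eistert sequence) should give the α-diazoketone whose diazo carbon becomes C6, excess CH2N2 taking up the HCl.

Step 4
Reactants: 6 4-methoxybenzyl alcohol; 7 ethyl 2-(diethoxyphosphoryl)acrylate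
Product: 8 ethyl 2-(diethoxyphosphoryl)-3-[(4-methoxybenzyl)oxy]propanoate
Conditions: KOtBu (cat.), THF, 0 °C
Reagents that add atoms: none
Why: Base-catalysed oxa-Michael addition of the alcohol to the doubly activated vinylphosphonate should install the future C13–O bond.

Step 5
Reactants: 8 phosphono ester
Product: 9 2-(diethoxyphosphoryl)-3-[(4-methoxybenzyl)oxy]propanoic acid
Conditions: LiOH, THF–H2O, 0 °C; then dilute HCl
Reagents that add atoms: lithium hydroxide, [Li+].[OH-]
Why: Saponification; hydroxide should attack only the carboxylic ethyl ester, the phosphonate diester being inert at 0 °C, and short exposure limits retro-Michael loss of the alkoxide.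

Step 6
Reactants: 5 diazoketone; 9 phosphono acid
Product: 10 2-[(2R,4S)-4-methyl-5-oxotetrahydrofuran-2-yl]-2-oxoethyl 2-(diethoxyphosphoryl)-3-[(4-methoxybenzyl)oxy]propanoate
Conditions: Rh2(OAc)4 (cat.), CH2Cl2, rt
Reagents that add atoms: none
Why: Rhodium-carbenoid O–H insertion of an α-diazoketone into a carboxylic acid should give the α-acyloxy ketone under neutral conditions, so that C8 (α to the ketone) does not epimerise.

Step 7
Reactants: 10 acyloxy ketone
Product: 11 (3S,5R)-5-[4-{[(4-methoxybenzyl)oxy]methyl}-5-oxo-2,5-dihydrofuran-3-yl]-3-methyldihydrofuran-2(3H)-one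
Conditions: LiCl, DBU, MeCN, 0 °C
Reagents that add atoms: none
Why: Intramolecular Horner–Wadsworth–Emmons olefination of the phosphonoacetate onto the C7 ketone should close the butenolide (C7=C11) faster than the mild base can epimerise C8.

Step 8
Reactants: 11 butenolide lactone
Product: 13 (4R,6S)-3-{[(4-methoxybenzyl)oxy]methyl}-6-methyl-4,7-bis(triethylsilyloxy)-5,6-dihydrobenzofuran-2(4H)-one, via dilithium enolate 12 (not isolated)
Conditions: LiHMDS (2.2 equiv), THF, −78 to 0 °C; then Et3SiCl, −78 °C
Reagents that add atoms: chlorotriethylsilane, CC[Si](Cl)(CC)CC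
Why: Dieckmann condensation of an extended enolate (as in acylations of phthalide anions): LiHMDS removes the γ-proton at C6, the 2-oxidofuran attacks the γ-lactone carbonyl C1 through C6 to close ring B and release the C8 alkoxide, the new ketone is at once deprotonated to the stabilised dianion 12 (the driving force), and O-silylation of both oxygens gives 13 with C8 and C10 untouched.

Step 9
Reactants: 14 2-methyl-2-vinyloxirane; 6 4-methoxybenzyl alcohol
Product: 15 (R)-2-[(4-methoxybenzyl)oxy]-2-methylbut-3-en-1-ol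
Conditions: Pd2(dba)3·CHCl3 (cat.), N,N′-(cyclohexane-1,2-diyl)bis[2-(diphenylphosphino)benzamide] (enantiomer leading to (R)-15), Et3B (cat.), CH2Cl2, rt
Reagents that add atoms: none
Why: Palladium-catalysed dynamic kinetic asymmetric allylic etherification (Tsuji–Trost type); the boron co-catalyst should deliver the alkoxide to the more substituted terminus of the equilibrating π-allyl complex, and the chiral ligand sets the tertiary ether centre, the future C4 (R).

Step 10
Reactants: 15 (R)-alcohol
Product: 16 (R)-2-[(4-methoxybenzyl)oxy]-2-methylbut-3-enal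
Conditions: Dess–Martin periodinane, NaHCO3, CH2Cl2, 0 °C
Reagents that add atoms: none
Why: Dess–Martin oxidation of the primary alcohol; the α-carbon is quaternary, so the aldehyde can neither epimerise nor enolise.

Step 11
Reactants: 13 silyl dienol ether; 16 aldehyde
Product: 17 C6-quaternary aldol adduct (C1 ketone, C5 triethylsilyl ether)
Conditions: HNTf2 (cat.), CH2Cl2, −78 °C
Reagents that add atoms: none
Why: Triflimide-catalysed Mukaiyama aldol reaction with silyl transfer; C6 should add to the aldehyde from the α face through a chair-like transition state that keeps C8–OSiEt3 and C10–CH3 equatorial (side chain axial, lactone oxygen in the butenolide plane), and an antiperiplanar open transition state with the quaternary C4 over the small lactone oxygen instead of C7 should give the (5S) silyl ether.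

Step 12
Reactants: 17 ketone
Product: 18 C1 exocyclic methylene compound
Conditions: Zn, CH2Br2, TiCl4, THF–CH2Cl2, 0 °C to rt
Reagents that add atoms: dibromomethane, BrCBr
Why: Takai–Lombardo methylenation converts hindered, enolisable ketones into 1,1-disubstituted alkenes without touching lactones or silyl ethers, and brings in C2.

Step 13
Reactants: 18 exocyclic alkene
Product: 19 spiro-epoxide (oxirane oxygen β on C1, C2 cis to the C6 side chain)
Conditions: dimethyldioxirane, acetone, −20 °C
Reagents that add atoms: dimethyldioxirane, CC1(C)OO1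
Why: Electrophilic epoxidation of the most electron-rich (1,1-disubstituted) alkene; the axial C6 side chain blocks the α face, so oxygen should reach C1 from the β face, which places C2 cis to the side chain.

Step 14
Reactants: 19 spiro-epoxide
Product: 20 C1 tertiary vinyl carbinol
Conditions: Me3SI, n-BuLi, THF, −10 °C to rt
Reagents that add atoms: trimethylsulfonium iodide, C[S+](C)C.[I-]
Why: Corey–Chaykovsky-type sulfonium ylide chemistry; attack of the ylide on the epoxide CH2 terminus and ylide-mediated loss of Me2S should homologate the epoxide to the tertiary allylic alcohol with retention at C1.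

Step 15
Reactants: 20 diene (C1 vinyl and C4 vinyl)
Product: 21 cis-fused tricyclic cyclohexene (C2=C3)
Conditions: second-generation Grubbs catalyst RuCl2(=CHPh)(H2IMes)(PCy3) (cat.), CH2Cl2, 40 °C
Reagents that add atoms: none
Why: Ring-closing olefin metathesis: the ruthenium benzylidene exchanges with one monosubstituted vinyl group, the resulting alkylidene adds to the other vinyl group by [2+2] cycloaddition and cycloreversion, and ethylene is lost as the C2=C3 bond forms. The closest known reaction type is the ring-closing metathesis of 1,7-dienes to cyclohexenes flanked by tertiary allylic carbinol or ether centres. It closes the six-membered carbocycle ring A (C1–C2–C3–C4–C5–C6) onto ring B across the temporary C1–C6 bond as a cis-fused ring closure, so a cyclohexene is made where the target has a ten-membered ring. No stereocentre is created; the ring enforces the Z alkene, which is hydrogenated in step 16. The step needs reaction at the two vinyl groups only, secured because the one other alkene is the tetrasubstituted, electron-poor butenolide double bond. It also needs the C1 vinyl group gauche (cis) to the axial C6 side chain, secured by the β-face epoxidation of step 13.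

Step 16
Reactants: 21 tricyclic alkene
Product: 22 saturated tricycle
Conditions: H2 (1 atm), PtO2, EtOAc, rt
Reagents that add atoms: none
Why: Heterogeneous hydrogenation of the one disubstituted alkene; the tetrasubstituted conjugated butenolide alkene and the PMB ethers should survive PtO2 at 1 atm.

Step 17
Reactants: 22 bis(triethylsilyl) ether
Product: 23 C1,C5,C8-triol
Conditions: PPTS, MeOH, rt
Reagents that add atoms: none
Why: Acid-catalysed methanolysis should remove the two secondary triethylsilyl ethers, while the tertiary alcohol, the PMB ethers and the lactone are stable to PPTS.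

Step 18
Reactants: 23 triol
Product: 24 C8 senecioate
Conditions: 3-methylbut-2-enoyl chloride, pyridine, DMAP (cat.), CH2Cl2, −20 °C
Reagents that add atoms: 3-methylbut-2-enoyl chloride, CC(C)=CC(Cl)=O
Why: DMAP-catalysed acylation of the less hindered secondary alcohol at C8; the C5 alcohol lies between two fully substituted carbons and the C1 alcohol is tertiary.

Step 19
Reactants: 24 senecioate diol
Product: 25 C5 mesylate
Conditions: MsCl, Et3N, CH2Cl2, −20 to 0 °C
Reagents that add atoms: methanesulfonyl chloride, CS(Cl)(=O)=O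
Why: Sulfonylation through sulfene tolerates the hindered secondary C5 alcohol, and the tertiary C1 alcohol should not react.

Step 20
Reactants: 25 γ-mesyloxy tertiary alcohol
Product: 27 bis-PMB ether of the target skeleton, via potassium alkoxide 26 (not isolated)
Conditions: KHMDS, THF, −78 to −20 °C
Reagents that add atoms: none
Why: Grob (Wharton-type) fragmentation of a γ-sulfonyloxy alkoxide; the C1 alkoxide pushes into the C1–C6 bond, which in the cis-fused tricycle is anti-periplanar to the equatorial C5–OMs bond, so C1–C6 breaks, C5=C6 forms and mesylate leaves, C7 (equatorial on ring A) ends trans to C4, and the (Z)-alkylidene butenolide, the C1 ketone and the ten-membered ring should arise in one event while the C4 ether blocks a pinacol-type shift.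

Step 21
Reactants: 27 bis-PMB ether
Product: 28 C4,C13-diol
Conditions: DDQ, CH2Cl2–pH 7 buffer, 0 °C
Reagents that add atoms: none
Why: Oxidative cleavage of both PMB ethers by DDQ (hydride abstraction, hydrolysis of the oxocarbenium ions); the electron-poor dienyl lactone and the senecioate should not be oxidised.

Step 22
Reactants: 28 diol
Product: 29 target (CNP0186726.1)
Conditions: Ac2O, pyridine, DMAP (cat.), CH2Cl2, 0 °C
Reagents that add atoms: acetic anhydride, CC(=O)OC(C)=O
Why: Acetylation of the primary allylic alcohol only; the tertiary C4 alcohol is inert under these conditions.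

**Compound list**

1 | (R)-5-[(trityloxy)methyl]dihydrofuran-2(3H)-one | O=C1CC[C@H](COC(c2ccccc2)(c2ccccc2)c2ccccc2)O1 | starting material
2 | (3S,5R)-3-methyl-5-[(trityloxy)methyl]dihydrofuran-2(3H)-one | O=C1[C@@H](C)C[C@H](COC(c2ccccc2)(c2ccccc2)c2ccccc2)O1 | intermediate
3 | (2R,4S)-4-methyl-5-oxotetrahydrofuran-2-carboxylic acid | O=C1[C@@H](C)C[C@H](C(=O)O)O1 | intermediate
4 | (2R,4S)-4-methyl-5-oxotetrahydrofuran-2-carbonyl chloride | O=C1[C@@H](C)C[C@H](C(Cl)=O)O1 | intermediate (not isolated)
5 | (3S,5R)-5-(diazoacetyl)-3-methyldihydrofuran-2(3H)-one | O=C1[C@@H](C)C[C@H](C(=O)C=[N+]=[N-])O1 | intermediate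
6 | 4-methoxybenzyl alcohol | COc1ccc(CO)cc1 | starting material
7 | ethyl 2-(diethoxyphosphoryl)acrylate | CCOC(=O)C(=C)P(=O)(OCC)OCC | starting material
8 | ethyl 2-(diethoxyphosphoryl)-3-[(4-methoxybenzyl)oxy]propanoate (racemic) | CCOC(=O)C(COCc1ccc(OC)cc1)P(=O)(OCC)OCC | intermediate
9 | 2-(diethoxyphosphoryl)-3-[(4-methoxybenzyl)oxy]propanoic acid (racemic) | OC(=O)C(COCc1ccc(OC)cc1)P(=O)(OCC)OCC | intermediate
10 | 2-[(2R,4S)-4-methyl-5-oxotetrahydrofuran-2-yl]-2-oxoethyl 2-(diethoxyphosphoryl)-3-[(4-methoxybenzyl)oxy]propanoate (both epimers at the phosphonate carbon) | O=C1[C@@H](C)C[C@H](C(=O)COC(=O)C(COCc2ccc(OC)cc2)P(=O)(OCC)OCC)O1 | intermediate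
11 | (3S,5R)-5-[4-{[(4-methoxybenzyl)oxy]methyl}-5-oxo-2,5-dihydrofuran-3-yl]-3-methyldihydrofuran-2(3H)-one | O=C1[C@@H](C)C[C@H](C2=C(COCc3ccc(OC)cc3)C(=O)OC2)O1 | intermediate
12 | dilithium (4R,6S)-3-{[(4-methoxybenzyl)oxy]methyl}-6-methyl-2-oxo-2,4,5,6-tetrahydrobenzofuran-4,7-diolate | C[C@H]1C[C@@H]([O-])C2=C(COCc3ccc(OC)cc3)C(=O)OC2=C1[O-].[Li+].[Li+] | intermediate (not isolated)
13 | (4R,6S)-3-{[(4-methoxybenzyl)oxy]methyl}-6-methyl-4,7-bis(triethylsilyloxy)-5,6-dihydrobenzofuran-2(4H)-one | C[C@H]1C[C@@H](O[Si](CC)(CC)CC)C2=C(COCc3ccc(OC)cc3)C(=O)OC2=C1O[Si](CC)(CC)CC | intermediate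
14 | 2-methyl-2-vinyloxirane (racemic) | CC1(C=C)CO1 | starting material
15 | (R)-2-[(4-methoxybenzyl)oxy]-2-methylbut-3-en-1-ol | OC[C@](C)(OCc1ccc(OC)cc1)C=C | intermediate
16 | (R)-2-[(4-methoxybenzyl)oxy]-2-methylbut-3-enal | O=C[C@](C)(OCc1ccc(OC)cc1)C=C | intermediate
17 | (4R,6S,7aS)-7a-[(1S,2R)-2-[(4-methoxybenzyl)oxy]-2-methyl-1-(triethylsilyloxy)but-3-en-1-yl]-3-{[(4-methoxybenzyl)oxy]methyl}-6-methyl-4-(triethylsilyloxy)-5,6-dihydrobenzofuran-2,7(4H,7aH)-dione | C[C@H]1C[C@@H](O[Si](CC)(CC)CC)C2=C(COCc3ccc(OC)cc3)C(=O)O[C@@]2([C@@H](O[Si](CC)(CC)CC)[C@](C)(OCc4ccc(OC)cc4)C=C)C1=O | intermediate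
18 | 7-methylene analogue of 17 (C1=CH2 in place of the C1 ketone, all other centres as in 17) | C[C@H]1C[C@@H](O[Si](CC)(CC)CC)C2=C(COCc3ccc(OC)cc3)C(=O)O[C@@]2([C@@H](O[Si](CC)(CC)CC)[C@](C)(OCc4ccc(OC)cc4)C=C)C1=C | intermediate
19 | spiro-epoxide of 18 (oxirane on C1; oxygen on the β face, CH2 cis to the C6 side chain) | C[C@H]1C[C@@H](O[Si](CC)(CC)CC)C2=C(COCc3ccc(OC)cc3)C(=O)O[C@@]2([C@@H](O[Si](CC)(CC)CC)[C@](C)(OCc4ccc(OC)cc4)C=C)[C@]15CO5 | intermediate
20 | (1S)-tertiary vinyl carbinol (C1 carries β-OH and a vinyl group cis to the C6 side chain; other centres as in 17) | C[C@H]1C[C@@H](O[Si](CC)(CC)CC)C2=C(COCc3ccc(OC)cc3)C(=O)O[C@@]2([C@@H](O[Si](CC)(CC)CC)[C@](C)(OCc4ccc(OC)cc4)C=C)[C@]1(O)C=C | intermediate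
21 | (1R,4R,5S,6S,8R,10S)-1-hydroxy-4,13-bis[(4-methoxybenzyl)oxy]-5,8-bis(triethylsilyloxy)-1,6-cyclogermacra-2,7(11)-dien-6,12-olide (cis-fused rings A and B) | C[C@H]1C[C@@H](O[Si](CC)(CC)CC)C2=C(COCc4ccc(OC)cc4)C(=O)O[C@]23[C@@H](O[Si](CC)(CC)CC)[C@](C)(OCc5ccc(OC)cc5)C=C[C@]13O | intermediate
22 | (1S,4R,5S,6S,8R,10S)-1-hydroxy-4,13-bis[(4-methoxybenzyl)oxy]-5,8-bis(triethylsilyloxy)-1,6-cyclogermacr-7(11)-en-6,12-olide | C[C@H]1C[C@@H](O[Si](CC)(CC)CC)C2=C(COCc4ccc(OC)cc4)C(=O)O[C@]23[C@@H](O[Si](CC)(CC)CC)[C@](C)(OCc5ccc(OC)cc5)CC[C@]13O | intermediate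
23 | (1S,4R,5S,6S,8R,10S)-1,5,8-trihydroxy-4,13-bis[(4-methoxybenzyl)oxy]-1,6-cyclogermacr-7(11)-en-6,12-olide | C[C@H]1C[C@@H](O)C2=C(COCc4ccc(OC)cc4)C(=O)O[C@]23[C@@H](O)[C@](C)(OCc5ccc(OC)cc5)CC[C@]13O | intermediate
24 | 8-O-(3-methylbut-2-enoyl) derivative of 23 | C[C@H]1C[C@@H](OC(=O)C=C(C)C)C2=C(COCc4ccc(OC)cc4)C(=O)O[C@]23[C@@H](O)[C@](C)(OCc5ccc(OC)cc5)CC[C@]13O | intermediate
25 | 5-O-methanesulfonyl derivative of 24 | C[C@H]1C[C@@H](OC(=O)C=C(C)C)C2=C(COCc4ccc(OC)cc4)C(=O)O[C@]23[C@@H](OS(C)(=O)=O)[C@](C)(OCc5ccc(OC)cc5)CC[C@]13O | intermediate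
26 | potassium C1-alkoxide of 25 | C[C@H]1C[C@@H](OC(=O)C=C(C)C)C2=C(COCc4ccc(OC)cc4)C(=O)O[C@]23[C@@H](OS(C)(=O)=O)[C@](C)(OCc5ccc(OC)cc5)CC[C@]13[O-].[K+] | intermediate (not isolated)
27 | 4,13-bis-O-(4-methoxybenzyl) ether of the 13-deacetyl target (ten-membered ring, 5Z) | COc1ccc(COCC2=C3/C(=C/[C@](C)(OCc4ccc(OC)cc4)CCC(=O)[C@@H](C)C[C@H]3OC(=O)C=C(C)C)OC2=O)cc1 | intermediate
28 | 13-deacetyl target (C4,C13-diol) | OCC1=C2/C(=C/[C@](C)(O)CCC(=O)[C@@H](C)C[C@H]2OC(=O)C=C(C)C)OC1=O | intermediate
29 | CNP0186726.1, (4R,5Z,8R,10S)-13-acetoxy-4-hydroxy-1-oxo-8-(3-methylbut-2-enoyloxy)germacra-5,7(11)-dien-6,12-olide | CC(=O)OCC1=C2/C(=C/[C@](C)(O)CCC(=O)[C@@H](C)C[C@H]2OC(=O)C=C(C)C)OC1=O | target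

**Totals and risks**

Total step count: 22. Longest linear sequence: 18 steps (steps 1–3, 6–8, 11–22).

Steps most likely to fail:

Step 11. The acceptor-substituted, fully substituted silyl enol ether may add too slowly to the α-quaternary aldehyde. It may also add with poor facial selectivity at C6 or C5, since the aldehyde's own Felkin preference can oppose the ring control. The fallback makes the C5–C6 bond before ring B exists. It sets out from 11: O-silylation (Et3SiOTf, Et3N) would give the 2-(triethylsilyloxy)furan F1. Its vinylogous Mukaiyama aldol reaction with 16 at the still unsubstituted C6 (HNTf2 cat.) would give the γ-adduct F2 as its C5 triethylsilyl ether. LiHMDS would then close ring B by the Dieckmann reaction of step 8, the C8 alkoxide being trapped with Et3SiCl, and the route is rejoined at 17.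

Step 14. The basic, nucleophilic ylide may attack the lactone carbonyl or add in conjugate fashion to the butenolide instead of opening the hindered epoxide. The fallback sets out from 18: osmylation (OsO4 cat., N-methylmorpholine N-oxide) of the 1,1-disubstituted alkene from the same β face would give the diol F3. Selective oxidation of its primary alcohol (TEMPO cat., PhI(OAc)2) would give the α-hydroxy aldehyde F4, and Wittig methylenation (Ph3P=CH2) rejoins the route at 20.

Step 20. A 1,2-acyl shift of the lactone to the C1 alkoxide followed by pinacol-type ring contraction may compete. Twisting of ring A (syn-axial C4 methyl and lactone oxygen) may also spoil the anti-periplanar alignment and erode the alkene geometry. The fallback opens the C1–C6 bond before the ring is closed and closes C2–C3 directly on the open chain. It sets out from 20: methanolysis (PPTS) would give the triol F5, acylation at C8 the senecioate F6 and sulfonylation at C5 the mesylate F7. KHMDS would fragment this conformationally free bicycle to the open-chain (Z)-alkylidene butenolide vinyl ketone F8. Ring-closing metathesis at high dilution (second-generation Hoveyda–Grubbs catalyst RuCl2(=CH–C6H4-2-OiPr)(H2IMes)) would give the ten-membered (Z)-enone F9, and conjugate reduction with [(Ph3P)CuH]6 rejoins the route at 27.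

Further compounds
F1 | step 11 | (3S,5R)-5-[4-{[(4-methoxybenzyl)oxy]methyl}-5-(triethylsilyloxy)furan-3-yl]-3-methyldihydrofuran-2(3H)-one | O=C1[C@@H](C)C[C@H](c2coc(O[Si](CC)(CC)CC)c2COCc3ccc(OC)cc3)O1
F2 | step 11 | γ-adduct of F1 and 16: butenolide 11 carrying at C6 the (1R,2R)-2-[(4-methoxybenzyl)oxy]-2-methyl-1-(triethylsilyloxy)but-3-enyl chain (both C6 epimers) | O=C1[C@@H](C)C[C@H](C2=C(COCc3ccc(OC)cc3)C(=O)OC2[C@@H](O[Si](CC)(CC)CC)[C@](C)(OCc4ccc(OC)cc4)C=C)O1
F3 | step 14 | C1,C2-diol from 18 (C1 β-OH, CH2OH cis to the C6 side chain) | C[C@H]1C[C@@H](O[Si](CC)(CC)CC)C2=C(COCc3ccc(OC)cc3)C(=O)O[C@@]2([C@@H](O[Si](CC)(CC)CC)[C@](C)(OCc4ccc(OC)cc4)C=C)[C@]1(O)CO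
F4 | step 14 | α-hydroxy aldehyde from F3 (C2 = CHO) | C[C@H]1C[C@@H](O[Si](CC)(CC)CC)C2=C(COCc3ccc(OC)cc3)C(=O)O[C@@]2([C@@H](O[Si](CC)(CC)CC)[C@](C)(OCc4ccc(OC)cc4)C=C)[C@]1(O)C=O
F5 | step 20 | C1,C5,C8-triol from 20 (both triethylsilyl groups removed) | C[C@H]1C[C@@H](O)C2=C(COCc3ccc(OC)cc3)C(=O)O[C@@]2([C@@H](O)[C@](C)(OCc4ccc(OC)cc4)C=C)[C@]1(O)C=C
F6 | step 20 | 8-O-(3-methylbut-2-enoyl) derivative of F5 | C[C@H]1C[C@@H](OC(=O)C=C(C)C)C2=C(COCc3ccc(OC)cc3)C(=O)O[C@@]2([C@@H](O)[C@](C)(OCc4ccc(OC)cc4)C=C)[C@]1(O)C=C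
F7 | step 20 | 5-O-methanesulfonyl derivative of F6 | C[C@H]1C[C@@H](OC(=O)C=C(C)C)C2=C(COCc3ccc(OC)cc3)C(=O)O[C@@]2([C@@H](OS(C)(=O)=O)[C@](C)(OCc4ccc(OC)cc4)C=C)[C@]1(O)C=C
F8 | step 20 | open-chain (Z)-alkylidene butenolide with C1 vinyl ketone and C4 vinyl group (2,3-seco form of F9) | C=CC(=O)[C@@H](C)C[C@@H](OC(=O)C=C(C)C)C1=C(COCc2ccc(OC)cc2)C(=O)O/C1=C\[C@](C)(OCc3ccc(OC)cc3)C=C
F9 | step 20 | (2Z)-2,3-didehydro derivative of 27 (ten-membered enone) | COc1ccc(COCC2=C3/C(=C/[C@](C)(OCc4ccc(OC)cc4)/C=C\C(=O)[C@@H](C)C[C@H]3OC(=O)C=C(C)C)OC2=O)cc1
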